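## Retrosynthetic overview

1. The target comes from its 6,8-di-O-methyl ether; both aryl methyl ethers are cleaved last.
2. Lactone ring B is the only ring built (aromatic ring A is bought). It is closed by forming the C3–O2 bond in a catalytic enantioselective 6-exo hydrolactonisation of an open-chain 2-(alk-2-enyl)benzoic acid, which also sets C3 (R).
3. The alkenyl acid comes from cross-metathesis of 2-allyl-4,6-dimethoxybenzoic acid with (S)-dodec-11-en-3-ol.
4. The 2-allyl acid comes from carboxylate-directed ortho C–H allylation of 2,4-dimethoxybenzoic acid. The alkenol comes from (S)-1,2-epoxybutane and an oct-7-enyl Grignard reagent, so the side-chain carbinol (S) is taken from the chiral pool.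
5. Ring order: ring A is present from the start; ring B is closed in the penultimate step.

Assumption: the sense of induction of the step 4 catalyst cannot be predicted, so the catalyst enantiomer (both are made from (R)- or (S)-BINOL) that is found to deliver 3R is the one meant.

## Route

Step 1
Reactants: 1 (S)-1,2-epoxybutane; 2 8-bromooct-1-ene
Product: 4 (S)-dodec-11-en-3-ol, via oct-7-en-1-ylmagnesium bromide 3 (not isolated)
Conditions: 2, Mg, THF, 40 °C; then CuI (10 mol %), 1, THF, −30 → 0 °C; aq NH4Cl
Reagents that add atoms: none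
Why: Copper-catalysed Grignard opening of a terminal epoxide is an SN2 attack at the unsubstituted CH2, so the C–O stereocentre of 1 is not touched and the carbinol of 4 is S (the new chain still outranks ethyl, so the descriptor is unchanged).

Step 2
Reactants: 5 2,4-dimethoxybenzoic acid; 6 allyl acetate
Product: 7 2-allyl-4,6-dimethoxybenzoic acid
Conditions: [RuCl2(p-cymene)]2 (2.5 mol %), K3PO4 (0.5 equiv), 6 (3 equiv), MeCN, 50 °C
Reagents that add atoms: none
Why: Ruthenium-catalysed carboxylate-directed C–H allylation (ortho C–H ruthenation, insertion of allyl acetate, β-acetoxy elimination) can only occur at C6, the single C–H ortho to the carboxylate, and creates no stereocentre.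

Step 3
Reactants: 7 2-allyl-4,6-dimethoxybenzoic acid (2 equiv); 4 (S)-dodec-11-en-3-ol
Product: 8 2-[(2E,11S)-11-hydroxytridec-2-en-1-yl]-4,6-dimethoxybenzoic acid
Conditions: second-generation Hoveyda–Grubbs catalyst RuCl2(H2IMes)(=CH-C6H4-2-OiPr) (5 mol %), 1,4-benzoquinone (10 mol %), CH2Cl2, 40 °C, Ar sparge
Reagents that add atoms: none
Why: Olefin cross-metathesis of two unhindered terminal alkenes is driven by loss of ethene and tolerates the free acid and alcohol; excess 7 limits homodimer of 4, benzoquinone suppresses Ru–H allyl-to-propenyl migration, and the remote carbinol is untouched (E:Z about 5:1, used as such).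

Step 4
Reactants: 8 2-[(2E,11S)-11-hydroxytridec-2-en-1-yl]-4,6-dimethoxybenzoic acid
Product: 9 (3R)-3-[(9S)-9-hydroxyundecyl]-6,8-dimethoxy-3,4-dihydroisocoumarin
Conditions: chiral IDPi Brønsted acid (BINOL-derived imidodiphosphorimidate, N-triflyl core, bulky 3,3'-aryl groups; 10 mol %), cyclohexane/CHCl3 1:1, 5 Å MS, 50 °C
Reagents that add atoms: none
Why: Proposed new method: a confined, strongly acidic chiral imidodiphosphorimidate hydrogen-bonds the carboxylic acid of 8 and, inside its pocket, delivers its proton to the alkene carbon remote from the ring while the carboxyl oxygen attacks the nearer alkene carbon in a concerted, asynchronous 6-exo-trig addition, so the C3–O2 bond, ring B and the 3R centre arise in one catalyst-controlled enantio-determining event (the remote 9'S carbinol plays no part) and no free secondary cation is left for hydride shift, Friedel–Crafts attack on the electron-rich ring or migration into conjugation; the closest known reaction type is IDPi-catalysed asymmetric hydrolactonisation and hydroalkoxylation of 1,1-disubstituted alkenes, together with racemic TfOH- or AgOTf-catalysed hydrolactonisation of 1,2-dialkyl alkenoic acids, and what is new is the unactivated 1,2-dialkyl alkene, the benzoic acid nucleophile and the six-membered lactone.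

Step 5
Reactants: 9 (3R)-3-[(9S)-9-hydroxyundecyl]-6,8-dimethoxy-3,4-dihydroisocoumarin
Product: 10 (3R)-6,8-dihydroxy-3-[(9S)-9-hydroxyundecyl]-3,4-dihydroisocoumarin (CNP0340379.1)
Conditions: BBr3 (6 equiv), CH2Cl2, −78 °C → rt; aq NaHCO3
Reagents that add atoms: none
Why: BBr3 O-demethylation of aryl methyl ethers cleaves the carbonyl-chelated 8-OMe first and the 6-OMe at room temperature, while the secondary alcohol is only masked as a dibromoborate that hydrolyses on work-up and the lactone and both stereocentres are not touched.

## Compound list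

1 | (S)-1,2-epoxybutane | CC[C@H]1CO1 | starting material
2 | 8-bromooct-1-ene | C=CCCCCCCBr | starting material
3 | oct-7-en-1-ylmagnesium bromide | C=CCCCCCC[Mg]Br | intermediate
4 | (S)-dodec-11-en-3-ol | CC[C@H](O)CCCCCCCC=C | intermediate
5 | 2,4-dimethoxybenzoic acid | COc1ccc(C(=O)O)c(OC)c1 | starting material
6 | allyl acetate | CC(=O)OCC=C | starting material
7 | 2-allyl-4,6-dimethoxybenzoic acid | C=CCc1cc(OC)cc(OC)c1C(=O)O | intermediate
8 | 2-[(2E,11S)-11-hydroxytridec-2-en-1-yl]-4,6-dimethoxybenzoic acid | CC[C@H](O)CCCCCCC/C=C/Cc1cc(OC)cc(OC)c1C(=O)O | intermediate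
9 | (3R)-3-[(9S)-9-hydroxyundecyl]-6,8-dimethoxy-3,4-dihydroisocoumarin | CC[C@H](O)CCCCCCCC[C@@H]1Cc2cc(OC)cc(OC)c2C(=O)O1 | intermediate
10 | (3R)-6,8-dihydroxy-3-[(9S)-9-hydroxyundecyl]-3,4-dihydroisocoumarin | CC[C@H](O)CCCCCCCC[C@@H]1Cc2cc(O)cc(O)c2C(=O)O1 | target

## Step count and risks

Total steps: 5. Longest linear sequence: 4 steps (5 → 7 → 8 → 9 → 10; the branch 1 → 4 joins at step 3).

**Step 4 (proposed new hydrolactonisation).**
- Risks: a 1,2-dialkyl alkene is much harder to protonate than the 1,1-disubstituted alkenes used so far; the E and Z isomers of 8 may respond differently; and the C3 epimer of 9 cannot be separated, so the selectivity must be high.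
- Fallback (known chemistry): sets out from 1 and 5 and comes back at 9.
  - Commercial 9-bromonon-1-ene is converted with Mg in THF into non-8-en-1-ylmagnesium bromide F1.
  - F1 opens 1 under CuI catalysis to give (S)-tridec-12-en-3-ol F2.
  - Epoxidation with mCPBA gives (3S)-11-(oxiran-2-yl)undecan-3-ol F3 as a 1:1 mixture of oxirane epimers.
  - Jacobsen hydrolytic kinetic resolution with (R,R)-Co(salen)(OAc) (the catalyst antipode that hydrolyses the 2S oxirane) and 0.55 equiv water leaves (3S)-11-[(2R)-oxiran-2-yl]undecan-3-ol F4.
  - Palladium-catalysed carboxylate-directed ortho C–H alkylation of 5 with F4 (Pd(OAc)2, N-acetyl-tert-leucine, KOAc, (CF3)2CHOH, 75 °C) breaks only the terminal C–O bond of the oxirane. The resulting alkoxide lactonises in the flask to 9 with the oxirane stereocentre retained as 3R.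

**Step 3 (cross-metathesis).**
- Risks: allyl-to-propenyl migration in 7, statistical homodimers, and an E/Z mixture that step 4 may not tolerate.
- Fallback: sets out from 4 and 5 and comes back at 8.
  - Ozonolysis of 4 (O3, CH2Cl2/MeOH, −78 °C; Me2S) gives (9S)-9-hydroxyundecanal F5.
  - Vinylmagnesium bromide (2.5 equiv, THF, −78 → 0 °C) gives (11S)-tridec-1-ene-3,11-diol F6; both C3 epimers are usable because that carbon becomes sp2.
  - The ruthenium C–H allylation of step 2 ([RuCl2(p-cymene)]2, K3PO4, CF3CH2OH, 60 °C) accepts secondary allylic alcohols as allyl donors (insertion, then β-hydroxide elimination). It joins F6 to 5 and gives 8 directly, as the E isomer and without metathesis.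

**Step 5 (global demethylation with a free secondary alcohol).**
- Risks: partial conversion of the carbinol into a bromide, or incomplete cleavage of the 6-OMe.
- Fallback: sets out from 9 and comes back at 10.
  - Acetylation of 9 (Ac2O, pyridine, DMAP) gives (3S)-11-[(3R)-6,8-dimethoxy-1-oxo-3,4-dihydro-1H-isochromen-3-yl]undecan-3-yl acetate F7.
  - BBr3 (CH2Cl2, −78 °C → rt) gives (3S)-11-[(3R)-6,8-dihydroxy-1-oxo-3,4-dihydro-1H-isochromen-3-yl]undecan-3-yl acetate F8.
  - K2CO3 in MeOH at rt followed by aq HCl removes the acetate (any ring-opened hydroxy ester relactonises on acidification) and gives 10.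

## Further compounds

F1 | step 4 | non-8-en-1-ylmagnesium bromide | C=CCCCCCCC[Mg]Br
F2 | step 4 | (S)-tridec-12-en-3-ol | CC[C@H](O)CCCCCCCCC=C
F3 | step 4 | (3S)-11-(oxiran-2-yl)undecan-3-ol (both oxirane epimers) | CC[C@H](O)CCCCCCCCC1CO1
F4 | step 4 | (3S)-11-[(2R)-oxiran-2-yl]undecan-3-ol | CC[C@H](O)CCCCCCCC[C@@H]1CO1
F5 | step 3 | (9S)-9-hydroxyundecanal | CC[C@H](O)CCCCCCCC=O
F6 | step 3 | (11S)-tridec-1-ene-3,11-diol (both C3 epimers) | CC[C@H](O)CCCCCCCC(O)C=C
F7 | step 5 | (3S)-11-[(3R)-6,8-dimethoxy-1-oxo-3,4-dihydro-1H-isochromen-3-yl]undecan-3-yl acetate | CC[C@H](OC(C)=O)CCCCCCCC[C@@H]1Cc2cc(OC)cc(OC)c2C(=O)O1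
F8 | step 5 | (3S)-11-[(3R)-6,8-dihydroxy-1-oxo-3,4-dihydro-1H-isochromen-3-yl]undecan-3-yl acetate | CC[C@H](OC(C)=O)CCCCCCCC[C@@H]1Cc2cc(O)cc(O)c2C(=O)O1
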